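Assumption: the neutral guanidine tautomer drawn is the target. It is handled as its hydrochloride and free-based in the last work-up.

## Retrosynthetic overview
1. The allyl sulfone C–S bond is cut last, giving the C20 allylic alcohol and 2-guanidinoethanesulfinic acid (hypotaurocyamine).
2. The key cut is the C7–C8 C(sp2)–C(sp3) bond of the side chain. It gives a C11 ring alcohol and a C9 (E)-alkenyl iodide, joined under visible light by Ni/Ir deoxygenative alkenylation.
3. The ring alcohol comes from (R)-carvone. Conjugate methylation and enolate alkylation set both stereocentres relative to the isopropenyl group, which is then excised. The ketone becomes the ring C(Me)=CH through its enol triflate.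
4. The alkenyl iodide comes from 3-pentyn-1-ol and methyl but-2-ynoate. Syn-carbocupration and syn-hydrozirconation fix the two E-alkenes.
5. No ring is formed. The only carbocycle is bought with carvone.

## Route

**Step 1**
Reactants: 1, (R)-(−)-carvone; 2, tert-butyl bromoacetate
Product: 3, tert-butyl 2-[(1S,2R,4R)-1,2-dimethyl-6-oxo-4-(prop-1-en-2-yl)cyclohexyl]acetate
Conditions: Me2CuLi (1.3 equiv), Et2O, 0 °C; then 2 (3 equiv), THF/DMPU, −20 °C → rt
Reagents that add atoms: lithium dimethylcuprate, [Li+].C[Cu-]C; tert-butyl bromoacetate (2), BrCC(=O)OC(C)(C)C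
Why: In this tandem cuprate conjugate addition–enolate alkylation, methyl adds axially, trans to the equatorial isopropenyl group (setting the CH–CH3 centre), and the regiodefined tetrasubstituted enolate is then C-alkylated axially on the face anti to the new pseudo-axial methyl, so the quaternary centre forms with the two methyls cis (expected dr ≥10:1).

**Step 2**
Reactants: 3
Product: 4, tert-butyl 2-[(1S,2R)-1,2-dimethyl-6-oxocyclohexyl]acetate
Conditions: O3, MeOH, −78 °C; then PhSH (1.5 equiv), FeSO4·7H2O (1.2 equiv), −78 °C → rt
Reagents that add atoms: none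
Why: Hydrodealkenylation (ozonolysis to the α-methoxy hydroperoxide, Fe(II) reduction to the alkoxyl radical, β-scission with loss of methyl acetate, then H-atom transfer from the thiol) replaces the isopropenyl control element by H without touching the ketone, the ester or the two stereocentres.

**Step 3**
Reactants: 4
Product: 5, tert-butyl 2-[(1S,6R)-1,6-dimethyl-2-(trifluoromethylsulfonyloxy)cyclohex-2-en-1-yl]acetate
Conditions: KHMDS (1.2 equiv), THF, −78 °C; PhNTf2, −78 → 0 °C
Reagents that add atoms: N-phenylbis(trifluoromethanesulfonimide), O=S(=O)(N(c1ccccc1)S(=O)(=O)C(F)(F)F)C(F)(F)F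
Why: In this kinetic enolisation and O-triflation, the quaternary α-carbon leaves only one enolisable side of the ketone, and the hindered, less acidic tert-butyl ester is not deprotonated or attacked at −78 °C.

**Step 4**
Reactants: 5
Product: 6, tert-butyl 2-[(1S,6R)-1,2,6-trimethylcyclohex-2-en-1-yl]acetate
Conditions: MeMgBr (1.8 equiv), Fe(acac)3 (10 mol %), THF/NMP, −30 → 0 °C
Reagents that add atoms: methylmagnesium bromide, C[Mg]Br
Why: Iron-catalysed Kumada-type coupling of the alkenyl triflate is much faster than Grignard addition to a tert-butyl ester, and it places the ring C(Me)=CH alkene regiospecifically.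

**Step 5**
Reactants: 6
Product: 7, 2-[(1S,6R)-1,2,6-trimethylcyclohex-2-en-1-yl]ethan-1-ol
Conditions: LiAlH4, Et2O, 0 °C → rt
Reagents that add atoms: none
Why: Hydride reduction of the ester gives the primary alcohol, and the isolated trisubstituted alkene and both stereocentres are inert.

**Step 6**
Reactants: 8, pent-3-yn-1-ol
Product: 9, 5-iodopent-2-yne
Conditions: I2, PPh3, imidazole, CH2Cl2, 0 °C
Reagents that add atoms: iodine, II
Why: Appel-type iodination of an unhindered primary alcohol leaves the internal alkyne untouched.

**Step 7**
Reactants: 9; 10, methyl but-2-ynoate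
Product: 11, methyl (E)-3-methyloct-2-en-6-ynoate
Conditions: 9 (2 equiv), t-BuLi (4 equiv), Et2O/pentane, −78 °C; CuI (1 equiv), −40 °C; 10 (1 equiv), −78 °C; MeOH quench at −78 °C
Reagents that add atoms: none
Why: Li–I exchange gives the Gilman cuprate, which adds syn across the ynoate (carbocupration/conjugate addition), and protonating the alkenylcopper at −78 °C retains geometry, leaving the chain trans to the ester (E ≥95:5).

**Step 8**
Reactants: 11
Product: 12, (E)-3-methyloct-2-en-6-yn-1-ol
Conditions: DIBAL-H (2.3 equiv), CH2Cl2, −78 °C
Reagents that add atoms: none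
Why: 1,2-Reduction of the enoate gives the allylic alcohol without affecting alkene geometry or the alkyne at low temperature.

**Step 9**
Reactants: 12
Product: 13, (2E,6E)-7-iodo-3-methylocta-2,6-dien-1-ol
Conditions: Cp2Zr(H)Cl (3 equiv), THF, rt → 45 °C, dark; then I2, 0 °C
Reagents that add atoms: iodine, II
Why: In this syn-hydrozirconation/iodinolysis, one equivalent of reagent is consumed by the OH, the excess equilibrates Zr onto the less hindered methyl-bearing alkyne carbon (about 9:1, isomers separable), iodination proceeds with retention to the (E)-2-iodoalkene, and the trisubstituted alkene does not react.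

**Step 10 (key step)**
Reactants: 7 (1.3 equiv); 13 (1.0 equiv)
Product: 14, (2E,6E)-3,7-dimethyl-9-[(1S,6R)-1,2,6-trimethylcyclohex-2-en-1-yl]nona-2,6-dien-1-ol
Conditions: (i) 7, 5,7-di-tert-butyl-3-phenylbenzoxazolium BF4 (1.25 equiv), pyridine, MTBE, rt, filter; (ii) 13, [Ir(ppy)2(dtbbpy)]PF6 (1.5 mol %), NiBr2·dtbbpy (7.5 mol %), quinuclidine (1.8 equiv), phthalimide (0.3 equiv), DMA/MTBE, 450 nm LEDs, rt
Reagents that add atoms: none
Why: Proposed new method: deoxygenative C(sp3)–C(sp2) alkenylation of a benzoxazolium-activated primary alcohol with a stereodefined, unactivated trisubstituted alkenyl iodide — the OH of 7 condenses with the salt to a 2-alkoxybenzoxazoline, excited Ir(III) oxidises its anilinic nitrogen, quinuclidine removes the acidified C2–H, and β-scission of the resulting radical (driven by carbamate C=O formation) releases the primary radical ring–CH2CH2•, while dtbbpy–Ni(0) inserts into the C–I bond of 13 with retention, captures the radical and reductively eliminates from Ni(III), and Ir(II) returns Ni(I) to Ni(0) in a redox-neutral cycle; it should succeed because this radical has only slow self-reactions (4-exo/5-endo closure, carbon-to-carbon 1,5-H shift), unconjugated trisubstituted alkenes lie far above the sensitiser triplet energy so E geometry is kept, and the OH of 13 is not activated since the adduct of 7 is pre-formed and filtered free of salt; the closest known reactions are the metallaphotoredox deoxygenative arylation of such alcohol adducts with aryl halides and Ni-catalysed alkyl-radical/alkenyl-halide couplings from acids or halides.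

**Step 11**
Reactants: 15, hypotaurine (2-aminoethanesulfinic acid); 16, 1H-pyrazole-1-carboxamidine hydrochloride
Product: 17, hypotaurocyamine (2-guanidinoethanesulfinic acid, zwitterion)
Conditions: Na2CO3 (1 equiv), degassed H2O, rt, 16 h; crystallise from H2O/EtOH
Reagents that add atoms: 1H-pyrazole-1-carboxamidine hydrochloride (16), Cl.NC(=N)n1cccn1
Why: In this amidine-transfer guanylation of the primary amine, pyrazole is the leaving group and the sulfinate is a spectator under air-free aqueous conditions.

**Step 12**
Reactants: 14; 17 (1.3 equiv)
Product: 18, agelasidine C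
Conditions: 17 + HCl (1.3 equiv, MeOH), then 14, Pd(PPh3)4 (5 mol %), DMSO/THF, 40 °C; work-up over OH-form anion-exchange resin
Reagents that add atoms: none
Why: In this Tsuji–Trost-type dehydrative allylic sulfonylation, the free sulfinic acid activates the allylic OH for Pd(0) ionisation, soft S-attack occurs at the primary terminus, any tertiary sulfone re-ionises so the linear (E)-sulfone accumulates, and the guanidinium stays protonated so N-allylation is suppressed.

## Compound list
1 | (R)-(−)-carvone | CC1=CC[C@H](CC1=O)C(C)=C | starting material
2 | tert-butyl bromoacetate | BrCC(=O)OC(C)(C)C | starting material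
3 | tert-butyl 2-[(1S,2R,4R)-1,2-dimethyl-6-oxo-4-(prop-1-en-2-yl)cyclohexyl]acetate | O=C1C[C@H](C(C)=C)C[C@@H](C)[C@]1(C)CC(=O)OC(C)(C)C | intermediate
4 | tert-butyl 2-[(1S,2R)-1,2-dimethyl-6-oxocyclohexyl]acetate | O=C1CCC[C@@H](C)[C@]1(C)CC(=O)OC(C)(C)C | intermediate
5 | tert-butyl 2-[(1S,6R)-1,6-dimethyl-2-(triflyloxy)cyclohex-2-en-1-yl]acetate | O=S(=O)(OC1=CCC[C@@H](C)[C@]1(C)CC(=O)OC(C)(C)C)C(F)(F)F | intermediate
6 | tert-butyl 2-[(1S,6R)-1,2,6-trimethylcyclohex-2-en-1-yl]acetate | CC1=CCC[C@@H](C)[C@]1(C)CC(=O)OC(C)(C)C | intermediate
7 | 2-[(1S,6R)-1,2,6-trimethylcyclohex-2-en-1-yl]ethan-1-ol | CC1=CCC[C@@H](C)[C@]1(C)CCO | intermediate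
8 | pent-3-yn-1-ol | CC#CCCO | starting material
9 | 5-iodopent-2-yne | CC#CCCI | intermediate
10 | methyl but-2-ynoate | CC#CC(=O)OC | starting material
11 | methyl (E)-3-methyloct-2-en-6-ynoate | CC#CCC/C(C)=C/C(=O)OC | intermediate
12 | (E)-3-methyloct-2-en-6-yn-1-ol | CC#CCC/C(C)=C/CO | intermediate
13 | (2E,6E)-7-iodo-3-methylocta-2,6-dien-1-ol | I/C(C)=C/CC/C(C)=C/CO | intermediate
14 | (2E,6E)-3,7-dimethyl-9-[(1S,6R)-1,2,6-trimethylcyclohex-2-en-1-yl]nona-2,6-dien-1-ol | CC1=CCC[C@@H](C)[C@]1(C)CC/C(C)=C/CC/C(C)=C/CO | intermediate
15 | hypotaurine | NCCS(=O)O | starting material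
16 | 1H-pyrazole-1-carboxamidine hydrochloride | Cl.NC(=N)n1cccn1 | starting material
17 | hypotaurocyamine (2-guanidinoethanesulfinic acid) | NC(=N)NCCS(=O)O | intermediate
18 | agelasidine C | CC1=CCC[C@@H](C)[C@]1(C)CC/C(C)=C/CC/C(C)=C/CS(=O)(=O)CCN=C(N)N | target

## Summary
Total steps: 12.
Longest linear sequence: 7 (steps 1, 2, 3, 4, 5, 10, 12).

Steps most likely to fail:
1. **Step 10 (proposed new alkenylation).** The risks are β-hydride loss or H-shift of the primary radical, interference from the free allylic OH, and slow Ni turnover with a trisubstituted alkenyl iodide. Fallback (known chemistry, +1 step): convert 7 to the primary bromide by an Appel reaction. Then join it to 13 by the established Ni/bipyridine electroreductive alkyl-halide/alkenyl-halide cross-electrophile coupling in an undivided cell with a sacrificial anode. This generates the same radical by halogen abstraction instead of alcohol activation.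
2. **Step 1 (one-pot trapping of the copper-containing enolate).** The risks are sluggish C-alkylation, over-alkylation at C6, and consumption of 2 by methylcopper. Fallback (+1 step): trap the conjugate-addition enolate with TMSCl and isolate the regiodefined silyl enol ether. Regenerate a copper-free lithium enolate with MeLi and alkylate it with 2. The facial bias is the same.
3. **Step 12 (direct Pd sulfonylation of the free alcohol with a zwitterion-derived sulfinic acid).** The risks are poor ionisation, sulfinic acid disproportionation, and partial E/Z erosion through the π-allyl. Fallback (+1 step): switch to SN2. Convert 14 to the allylic bromide (MsCl, Et3N, then LiBr, −40 → 0 °C) and S-alkylate zwitterion 17 in DMF/H2O at rt, which keeps the alkene geometry.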